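**Plan**
The retrosynthesis first removes the two O–S bonds (O7, O4') and the three benzyl ethers (O3, O5, O3'), then opens ring C at O1–C8a, then cuts C3–C4 (aldol) and C2–C1' (aryllithium acylation).
The enabling feature is that O1 of ring C sits on C8a of ring A, next to C4a, which carries the C4 carbonyl. An ortho-bromo aroyl unit and the enol oxygen of a 1,3-diketone can therefore be joined at O1–C8a, and no free ortho-phenol is needed at any stage.
Forward, rings A and B are bought as arenes, joined through the C2–C3–C4 chain by aldol addition and oxidation, and ring C is the only ring formed, by copper O-arylation.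
MOM ethers mark the two oxygens to be sulfated (O7, O4'); benzyl ethers mask O3, O5 and O3' until the last step.
The target has no stereocentre; those formed in the aldol step are erased by oxidation and by closure of the pyranone.

Key step: step 10

Assumption: aryl hydrogen sulfates are strong acids that are handled as salts. The two sulfated compounds of the route are drawn as the free acids of the target SMILES, and counter-ion exchange (salt formation after sulfation, release of the acid on an H+-form resin at the end) is treated as work-up.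

**Route**

Step 1
Reactants: 1 5-bromoresorcinol
Product: 3 2-bromo-4,6-dihydroxybenzaldehyde, via iminium chloride 2 (not isolated)
Conditions: POCl3, DMF, MeCN, 0 °C to rt; then H2O, 50 °C
Reagents that add atoms: N,N-dimethylformamide CN(C)C=O; water O
Why: Vilsmeier–Haack formylation, in which the chloroiminium ion should attack the position para to one hydroxyl and ortho to the other (next to bromine), as in the formylation of orcinol, and hydrolysis of iminium salt 2 releases the aldehyde.

Step 2
Reactants: 3 2-bromo-4,6-dihydroxybenzaldehyde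
Product: 4 2-bromo-6-hydroxy-4-(methoxymethoxy)benzaldehyde
Conditions: MOMCl (1.05 equiv), K2CO3, acetone, 0 °C to rt
Reagents that add atoms: chloromethyl methyl ether COCCl
Why: Williamson-type O-alkylation should be selective for the para hydroxyl because the ortho hydroxyl is tied up in a hydrogen bond to the formyl group and is the weaker nucleophile.

Step 3
Reactants: 4 2-bromo-6-hydroxy-4-(methoxymethoxy)benzaldehyde
Product: 5 2-(benzyloxy)-6-bromo-4-(methoxymethoxy)benzaldehyde
Conditions: BnBr, K2CO3, DMF, 60 °C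
Reagents that add atoms: benzyl bromide BrCc1ccccc1
Why: Williamson ether synthesis under more forcing conditions alkylates the remaining chelated phenol, so the future O5 and O7 carry orthogonal ethers.

Step 4
Reactants: 6 2-(benzyloxy)phenol
Product: 7 2-(benzyloxy)-4-bromophenol
Conditions: NBS, MeCN, 0 °C
Reagents that add atoms: N-bromosuccinimide O=C1CCC(=O)N1Br
Why: Electrophilic aromatic bromination should go para to the free hydroxyl, the strongest director, which places the halogen at the future C1' (para to O4', meta to O3').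

Step 5
Reactants: 7 2-(benzyloxy)-4-bromophenol
Product: 8 2-(benzyloxy)-4-bromo-1-(methoxymethoxy)benzene
Conditions: MOMCl, K2CO3, acetone, rt
Reagents that add atoms: chloromethyl methyl ether COCCl
Why: Williamson-type protection gives a MOM ether that tolerates the organolithium, enolate and carbonate steps ahead and is later cleaved without touching benzyl ethers.

Step 6
Reactants: 9 benzyloxyacetyl chloride
Product: 10 2-(benzyloxy)-N-methoxy-N-methylacetamide
Conditions: MeNH(OMe)·HCl, K2CO3, CH2Cl2/H2O, 0 °C
Reagents that add atoms: N,O-dimethylhydroxylamine hydrochloride CNOC.Cl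
Why: Schotten–Baumann N-acylation of the hydroxylamine by the acid chloride gives the Weinreb amide.

Step 7
Reactants: 8 2-(benzyloxy)-4-bromo-1-(methoxymethoxy)benzene; 10 2-(benzyloxy)-N-methoxy-N-methylacetamide
Product: 13 2-(benzyloxy)-1-[3-(benzyloxy)-4-(methoxymethoxy)phenyl]ethan-1-one, via aryllithium 11 (not isolated), via lithium hemiaminal adduct 12 (not isolated)
Conditions: n-BuLi, THF, −78 °C; then 10, −78 to 0 °C; H2O
Reagents that add atoms: none
Why: Bromine–lithium exchange followed by Weinreb ketone synthesis, in which the chelated tetrahedral adduct 12 resists a second addition and collapses to the ketone only on quench, forming C2–C1'.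

Step 8
Reactants: 13 2-(benzyloxy)-1-[3-(benzyloxy)-4-(methoxymethoxy)phenyl]ethan-1-one; 5 2-(benzyloxy)-6-bromo-4-(methoxymethoxy)benzaldehyde
Product: 15 2-(benzyloxy)-3-[2-(benzyloxy)-6-bromo-4-(methoxymethoxy)phenyl]-1-[3-(benzyloxy)-4-(methoxymethoxy)phenyl]-3-hydroxypropan-1-one, via lithium enolate 14 (not isolated)
Conditions: LiN(SiMe3)2, THF, −78 °C; then 5, −78 °C; AcOH quench at −78 °C
Reagents that add atoms: none
Why: Directed aldol addition of the chelated Z-lithium enolate of the α-benzyloxy ketone to the non-enolisable aldehyde forms C3–C4; the two new stereocentres arise without control (racemic diastereomer mixture) and both are removed later, and the cold acidic quench should prevent retro-aldol.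

Step 9
Reactants: 15 2-(benzyloxy)-3-[2-(benzyloxy)-6-bromo-4-(methoxymethoxy)phenyl]-1-[3-(benzyloxy)-4-(methoxymethoxy)phenyl]-3-hydroxypropan-1-one
Product: 16 2-(benzyloxy)-1-[2-(benzyloxy)-6-bromo-4-(methoxymethoxy)phenyl]-3-[3-(benzyloxy)-4-(methoxymethoxy)phenyl]propane-1,3-dione
Conditions: Dess–Martin periodinane, CH2Cl2, 0 °C to rt
Reagents that add atoms: none
Why: Dess–Martin oxidation of the secondary benzylic alcohol gives the 2-benzyloxy-1,3-diketone under near-neutral conditions that spare MOM ethers, benzyl ethers and the aryl bromide, and it erases the carbinol stereocentre.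

Step 10
Reactants: 16 2-(benzyloxy)-1-[2-(benzyloxy)-6-bromo-4-(methoxymethoxy)phenyl]-3-[3-(benzyloxy)-4-(methoxymethoxy)phenyl]propane-1,3-dione
Product: 18 3,5-bis(benzyloxy)-2-[3-(benzyloxy)-4-(methoxymethoxy)phenyl]-7-(methoxymethoxy)chromen-4-one, via potassium enolate 17 (not isolated)
Conditions: CuI (10 mol %), 1,10-phenanthroline (20 mol %), K2CO3 (2 equiv), DMF, 90 °C
Reagents that add atoms: none
Why: K2CO3 removes the doubly activated C3–H of 16 to give enolate 17, whose oxygen on the ring B side binds monovalent copper; oxidative addition of the neighbouring C8a–Br bond gives a trivalent copper aryl enolate in a seven-membered metallacycle, and C–O reductive elimination forges O1–C8a and returns the catalyst. The closest known reaction type is the copper-catalysed intramolecular Ullmann O-arylation of 1-(2-haloaryl)-1,3-diketones to chromones and flavones, which also tolerates a substituent on the central carbon. Ring C closes as a six-membered ring by attack of the enol oxygen on sp2 carbon C8a (6-exo-trig in the addition–elimination sense, with the C2=C3 enol bond inside the new ring), and because the ortho aroyl group activates the bromide, a copper-free addition–elimination can lead to the same bond. No stereocentre is formed, and the stereocentre at C3 of 16 is lost on enolisation. The step needs O- rather than C-arylation and reaction at only one carbonyl oxygen: only the enol oxygen on the ring B side reaches C8a through a six-membered array, whereas the central carbon or the ring A-side oxygen would have to close a four-membered ring. The two ring A alkoxy groups are meta to bromine and should not retard oxidative addition, and MOM and benzyl ethers are inert to carbonate in DMF.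

Step 11
Reactants: 18 3,5-bis(benzyloxy)-2-[3-(benzyloxy)-4-(methoxymethoxy)phenyl]-7-(methoxymethoxy)chromen-4-one
Product: 19 3,5-bis(benzyloxy)-2-[3-(benzyloxy)-4-hydroxyphenyl]-7-hydroxychromen-4-one
Conditions: HCl (1.25 M in MeOH), THF, 40 °C
Reagents that add atoms: none
Why: Acid-catalysed acetal exchange with methanol cleaves both MOM ethers as dimethoxymethane, while the benzyl ethers are not acetals and should persist under these mild conditions.

Step 12
Reactants: 19 3,5-bis(benzyloxy)-2-[3-(benzyloxy)-4-hydroxyphenyl]-7-hydroxychromen-4-one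
Product: 20 3,5-bis(benzyloxy)-2-[3-(benzyloxy)-4-(sulfooxy)phenyl]-4-oxo-4H-chromen-7-yl hydrogen sulfate
Conditions: SO3·pyridine (6 equiv), pyridine, 40 °C
Reagents that add atoms: sulfur trioxide–pyridine complex [O-]S(=O)(=O)[n+]1ccccc1
Why: O-sulfonation of phenols by the sulfur trioxide–pyridine complex can only occur at O7 and O4', since O3, O5 and O3' are blocked as benzyl ethers.

Step 13
Reactants: 20 3,5-bis(benzyloxy)-2-[3-(benzyloxy)-4-(sulfooxy)phenyl]-4-oxo-4H-chromen-7-yl hydrogen sulfate
Product: 21 3',5-dihydroxy-4',7-bis(sulfooxy)flavonol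
Conditions: H2 (1 atm), 10% Pd/C, MeOH/THF, rt
Reagents that add atoms: none
Why: Catalytic hydrogenolysis cleaves the three benzylic C–O bonds to toluene, whereas aryl sulfate monoesters (as their salts) are inert to H2 over Pd/C and the C2=C3 bond of a flavonol should not be reduced under these conditions.

**Compound list**
1 | 5-bromoresorcinol (5-bromobenzene-1,3-diol) | Oc1cc(O)cc(Br)c1 | starting material
2 | N-[(2-bromo-4,6-dihydroxyphenyl)methylidene]-N-methylmethanaminium chloride (not isolated) | C[N+](C)=Cc1c(Br)cc(O)cc1O.[Cl-] | intermediate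
3 | 2-bromo-4,6-dihydroxybenzaldehyde | O=Cc1c(Br)cc(O)cc1O | intermediate
4 | 2-bromo-6-hydroxy-4-(methoxymethoxy)benzaldehyde | O=Cc1c(Br)cc(OCOC)cc1O | intermediate
5 | 2-(benzyloxy)-6-bromo-4-(methoxymethoxy)benzaldehyde | O=Cc1c(Br)cc(OCOC)cc1OCc1ccccc1 | intermediate
6 | 2-(benzyloxy)phenol | Oc1ccccc1OCc1ccccc1 | starting material
7 | 2-(benzyloxy)-4-bromophenol | Oc1ccc(Br)cc1OCc1ccccc1 | intermediate
8 | 2-(benzyloxy)-4-bromo-1-(methoxymethoxy)benzene | COCOc1ccc(Br)cc1OCc1ccccc1 | intermediate
9 | benzyloxyacetyl chloride | O=C(Cl)COCc1ccccc1 | starting material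
10 | 2-(benzyloxy)-N-methoxy-N-methylacetamide | CON(C)C(=O)COCc1ccccc1 | intermediate
11 | [3-(benzyloxy)-4-(methoxymethoxy)phenyl]lithium (not isolated) | [Li]c1ccc(OCOC)c(OCc2ccccc2)c1 | intermediate
12 | lithium 2-(benzyloxy)-1-[3-(benzyloxy)-4-(methoxymethoxy)phenyl]-1-[methoxy(methyl)amino]ethan-1-olate (racemic, not isolated) | [Li]OC(COCc1ccccc1)(N(C)OC)c1ccc(OCOC)c(OCc2ccccc2)c1 | intermediate
13 | 2-(benzyloxy)-1-[3-(benzyloxy)-4-(methoxymethoxy)phenyl]ethan-1-one | O=C(COCc1ccccc1)c1ccc(OCOC)c(OCc2ccccc2)c1 | intermediate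
14 | lithium (Z)-2-(benzyloxy)-1-[3-(benzyloxy)-4-(methoxymethoxy)phenyl]ethen-1-olate (not isolated) | [Li]O/C(=C\OCc1ccccc1)c1ccc(OCOC)c(OCc2ccccc2)c1 | intermediate
15 | 2-(benzyloxy)-3-[2-(benzyloxy)-6-bromo-4-(methoxymethoxy)phenyl]-1-[3-(benzyloxy)-4-(methoxymethoxy)phenyl]-3-hydroxypropan-1-one (racemic mixture of diastereomers) | O=C(c1ccc(OCOC)c(OCc2ccccc2)c1)C(OCc1ccccc1)C(O)c1c(Br)cc(OCOC)cc1OCc1ccccc1 | intermediate
16 | 2-(benzyloxy)-1-[2-(benzyloxy)-6-bromo-4-(methoxymethoxy)phenyl]-3-[3-(benzyloxy)-4-(methoxymethoxy)phenyl]propane-1,3-dione (racemic, enolisable) | O=C(c1c(Br)cc(OCOC)cc1OCc1ccccc1)C(OCc1ccccc1)C(=O)c1ccc(OCOC)c(OCc2ccccc2)c1 | intermediate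
17 | potassium enolate of 16, negative oxygen on the ring B side (not isolated) | [K+].[O-]C(=C(OCc1ccccc1)C(=O)c1c(Br)cc(OCOC)cc1OCc1ccccc1)c1ccc(OCOC)c(OCc2ccccc2)c1 | intermediate
18 | 3,5-bis(benzyloxy)-2-[3-(benzyloxy)-4-(methoxymethoxy)phenyl]-7-(methoxymethoxy)chromen-4-one | O=c1c(OCc2ccccc2)c(-c2ccc(OCOC)c(OCc3ccccc3)c2)oc2cc(OCOC)cc(OCc3ccccc3)c12 | intermediate
19 | 3,5-bis(benzyloxy)-2-[3-(benzyloxy)-4-hydroxyphenyl]-7-hydroxychromen-4-one | O=c1c(OCc2ccccc2)c(-c2ccc(O)c(OCc3ccccc3)c2)oc2cc(O)cc(OCc3ccccc3)c12 | intermediate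
20 | 3,5-bis(benzyloxy)-2-[3-(benzyloxy)-4-(sulfooxy)phenyl]-4-oxo-4H-chromen-7-yl hydrogen sulfate | O=c1c(OCc2ccccc2)c(-c2ccc(OS(=O)(=O)O)c(OCc3ccccc3)c2)oc2cc(OS(=O)(=O)O)cc(OCc3ccccc3)c12 | intermediate
21 | 3',5-dihydroxy-4',7-bis(sulfooxy)flavonol (3,5-dihydroxy-2-[3-hydroxy-4-(sulfooxy)phenyl]-4-oxo-4H-chromen-7-yl hydrogen sulfate) | O=c1c(O)c(-c2ccc(OS(=O)(=O)O)c(O)c2)oc2cc(OS(=O)(=O)O)cc(O)c12 | target

**Count**
Total steps: 13. Longest linear sequence: 9 steps (steps 1–3 and 8–13 from 1, or steps 4, 5 and 7–13 from 6).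

**Steps most likely to fail**

Step 10. The diketone may fragment by retro-Claisen cleavage under hot carbonate, or oxidative addition may be slow because the doubly ortho-substituted aroyl group is twisted out of the plane of ring A. The fallback closes ring C at O1–C2 by cyclodehydration; it sets out from ketone 13 and returns at diol 19. Commercial 2,4,6-trihydroxybenzaldehyde (O=Cc1c(O)cc(O)cc1O) would be treated with MOMCl (2 equiv) and i-Pr2NEt to give 2-hydroxy-4,6-bis(methoxymethoxy)benzaldehyde F1. The remaining chelated phenol would be benzylated (BnBr, K2CO3, DMF) to 2-(benzyloxy)-4,6-bis(methoxymethoxy)benzaldehyde F2. Lithium enolate 14, made from 13 as in step 8, would add to F2 to give 2-(benzyloxy)-3-[2-(benzyloxy)-4,6-bis(methoxymethoxy)phenyl]-1-[3-(benzyloxy)-4-(methoxymethoxy)phenyl]-3-hydroxypropan-1-one F3. Dess–Martin oxidation would give 2-(benzyloxy)-1-[2-(benzyloxy)-4,6-bis(methoxymethoxy)phenyl]-3-[3-(benzyloxy)-4-(methoxymethoxy)phenyl]propane-1,3-dione F4. HCl in MeOH/THF would then strip the three MOM groups and dehydrate the liberated 2-hydroxyaryl diketone to the chromone, arriving at 19.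

Step 8. The aldolate of the hindered, doubly ortho-substituted aldehyde may revert (retro-aldol), or the enolate may be quenched by proton transfer, so that conversion stalls. The fallback is a Lewis acid Mukaiyama aldol in place of the base-mediated aldol; it sets out from ketone 13 and returns at aldol 15. TMSOTf and Et3N in CH2Cl2 would convert 13 into (Z)-{[2-(benzyloxy)-1-[3-(benzyloxy)-4-(methoxymethoxy)phenyl]ethenyl]oxy}trimethylsilane F5. F5 would add to aldehyde 5 under BF3·OEt2 at −78 °C, where the adduct is held as a boron chelate and cannot revert, and aqueous work-up should give 15.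

Step 11. Acidolysis of the peri 5-O-benzyl ether may accompany MOM cleavage and give mixtures. The fallback relies on the inertness of the chelated 5-hydroxyl instead of protecting it; it sets out from 18 and returns at target 21. Concentrated HCl in AcOH at 50 °C would deliberately remove both MOM groups and the 5-O-benzyl group to give 3-(benzyloxy)-2-[3-(benzyloxy)-4-hydroxyphenyl]-5,7-dihydroxychromen-4-one F6. SO3·pyridine should then sulfate only O7 and O4', because the 5-hydroxyl is locked in a hydrogen bond to the C4 carbonyl, giving 3-(benzyloxy)-2-[3-(benzyloxy)-4-(sulfooxy)phenyl]-5-hydroxy-4-oxo-4H-chromen-7-yl hydrogen sulfate F7. Hydrogenolysis over Pd/C would give 21.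

Further compounds
F1 | step 10 | 2-hydroxy-4,6-bis(methoxymethoxy)benzaldehyde | O=Cc1c(O)cc(OCOC)cc1OCOC
F2 | step 10 | 2-(benzyloxy)-4,6-bis(methoxymethoxy)benzaldehyde | O=Cc1c(OCc2ccccc2)cc(OCOC)cc1OCOC
F3 | step 10 | 2-(benzyloxy)-3-[2-(benzyloxy)-4,6-bis(methoxymethoxy)phenyl]-1-[3-(benzyloxy)-4-(methoxymethoxy)phenyl]-3-hydroxypropan-1-one (racemic mixture of diastereomers) | O=C(c1ccc(OCOC)c(OCc2ccccc2)c1)C(OCc1ccccc1)C(O)c1c(OCOC)cc(OCOC)cc1OCc1ccccc1
F4 | step 10 | 2-(benzyloxy)-1-[2-(benzyloxy)-4,6-bis(methoxymethoxy)phenyl]-3-[3-(benzyloxy)-4-(methoxymethoxy)phenyl]propane-1,3-dione | O=C(c1c(OCOC)cc(OCOC)cc1OCc1ccccc1)C(OCc1ccccc1)C(=O)c1ccc(OCOC)c(OCc2ccccc2)c1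
F5 | step 8 | (Z)-{[2-(benzyloxy)-1-[3-(benzyloxy)-4-(methoxymethoxy)phenyl]ethenyl]oxy}trimethylsilane | C[Si](C)(C)O/C(=C\OCc1ccccc1)c1ccc(OCOC)c(OCc2ccccc2)c1
F6 | step 11 | 3-(benzyloxy)-2-[3-(benzyloxy)-4-hydroxyphenyl]-5,7-dihydroxychromen-4-one | O=c1c(OCc2ccccc2)c(-c2ccc(O)c(OCc3ccccc3)c2)oc2cc(O)cc(O)c12
F7 | step 11 | 3-(benzyloxy)-2-[3-(benzyloxy)-4-(sulfooxy)phenyl]-5-hydroxy-4-oxo-4H-chromen-7-yl hydrogen sulfate | O=c1c(OCc2ccccc2)c(-c2ccc(OS(=O)(=O)O)c(OCc3ccccc3)c2)oc2cc(OS(=O)(=O)O)cc(O)c12
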